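**Plan**

- The target is ring A (gem-dimethyl acylfilicinic acid) – CH2 (M1) – ring B – CH2 (M2) – ring C (O-methylated acyl-methylphloroglucinol). Ring B is hexasubstituted: oxygen on B2, B4 and B6, M1 on B1, M2 on B3 and butanoyl on B5. This alternation of three oxygens with three carbon substituents is what a 3-siloxy-4-alkylcyclobutenone (B2–B5) and a 1-siloxyalkyne (B1, B6) give on benzannulation, so ring B can be made last.
- Retrosynthesis: remove the protecting groups and cut the B5–acyl bond. Cut ring B at B1–B2 and B5–B6 (B2–B3 opens and re-closes) into a cyclobutenone carrying the ring C arm and a siloxyalkyne carrying the ring A arm. Cut the cyclobutenone at B2–B5 and B3–B4 into a ketene (from a ring C propanoic acid) and triisopropylsiloxyethyne. Cut the siloxyalkyne at its C–O bond and at the M1–ring A bond.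
- Forward: ring C is elaborated from 2-methylphloroglucinol and the four-membered ring is added. Ring A is made from phloroglucinol and fitted with the ynol ether arm. Ring B is then formed by benzannulation, followed by desilylation, B5 acylation, hydrogenolysis and enol ether hydrolysis.
- Stereochemistry: the target has no stereocentre. The single centre of the cyclobutenone is racemic and vanishes on aromatisation. The Z silyl enol ether on ring A is only a temporary mask of the ketone.

Key step: step 16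

Assumption: ring A of the target is one tautomer of an enolised triketone, so its bis(methyl enol ether) is written as the cross-conjugated 3,5-dimethoxy dienone (both enol OH next to the CMe2 carbon etherified); any positional isomer would hydrolyse to the same ring A in step 20.

Abbreviations in names: TIPS = tri(propan-2-yl)silyl; Ar = 2,6-bis(benzyloxy)-3-butanoyl-4-methoxy-5-methylphenyl; Ar' = 3-butanoyl-2,6-dihydroxy-4-methoxy-5-methylphenyl; A = 5-butanoyl-2,4-dimethoxy-3,3-dimethyl-6-oxocyclohexa-1,4-dien-1-yl; A* = 2,4-dimethoxy-3,3-dimethyl-6-oxo-5-[(1Z)-1-(TIPS-oxy)but-1-en-1-yl]cyclohexa-1,4-dien-1-yl.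

**Route**

Step 1
Reactants: 1 ethynyltrimethylsilane
Product: 3 trimethyl[(TIPS-oxy)ethynyl]silane, via lithium 2-(trimethylsilyl)ethynolate 2 (not isolated)
Conditions: LiN(SiMe3)2, LiOO-t-Bu (from t-BuOOH and LiN(SiMe3)2), THF, −78 → 0 °C; then i-Pr3SiOTf, −78 °C → rt
Reagents that add atoms: tert-butyl hydroperoxide CC(C)(C)OO; triisopropylsilyl trifluoromethanesulfonate CC(C)[Si](C(C)C)(C(C)C)OS(=O)(=O)C(F)(F)F
Why: Oxygen transfer from the lithium peroxide to the lithium acetylide (acetylide-to-ynolate oxidation) gives ynolate 2, and the hard, bulky silyl triflate should cap it on oxygen to give the silyl ynol ether.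

Step 2
Reactants: 3 trimethyl[(TIPS-oxy)ethynyl]silane
Product: 4 (ethynyloxy)tri(propan-2-yl)silane (triisopropylsiloxyethyne)
Conditions: K2CO3 (0.2 equiv), MeOH–THF, 0 °C, short reaction time
Reagents that add atoms: none
Why: Base-catalysed methanolysis (protodesilylation of an alkynylsilane) should cleave the unhindered C(sp)–SiMe3 bond well before the hindered O–Si(i-Pr)3 bond.

Step 3
Reactants: 5 2-methylphloroglucinol
Product: 7 2,4,6-trihydroxy-3-methylbenzaldehyde, via aryliminium chloride 6 (not isolated)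
Conditions: POCl3, DMF, EtOAc, 0 °C → rt; then H2O, 50 °C
Reagents that add atoms: N,N-dimethylformamide CN(C)C=O; water O
Why: Vilsmeier–Haack formylation of the phloroglucinol ring, whose two free positions are equivalent and which is deactivated against a second formylation by the first.

Step 4
Reactants: 7 2,4,6-trihydroxy-3-methylbenzaldehyde
Product: 8 2,6-dihydroxy-4-methoxy-3-methylbenzaldehyde
Conditions: MeI (1.05 equiv), K2CO3 (1.0 equiv), acetone, rt
Reagents that add atoms: iodomethane CI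
Why: Williamson etherification should select the 4-OH, the only hydroxyl not hydrogen-bonded to the aldehyde and the most acidic one (para to the carbonyl); this places OMe next to the methyl group and the free ring position.

Step 5
Reactants: 8 2,6-dihydroxy-4-methoxy-3-methylbenzaldehyde
Product: 9 2,6-bis(benzyloxy)-4-methoxy-3-methylbenzaldehyde
Conditions: BnBr (2.5 equiv), K2CO3, DMF, 60 °C
Reagents that add atoms: benzyl bromide BrCc1ccccc1
Why: Williamson etherification of the two chelated hydroxyls under more forcing conditions; benzyl ethers tolerate the Lewis acid, base, heat and fluoride to come and leave by hydrogenolysis.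

Step 6
Reactants: 9 2,6-bis(benzyloxy)-4-methoxy-3-methylbenzaldehyde
Product: 10 methyl (2E)-3-[2,6-bis(benzyloxy)-4-methoxy-3-methylphenyl]prop-2-enoate
Conditions: (MeO)2P(O)CH2CO2Me, NaH, THF, 0 °C → rt
Reagents that add atoms: trimethyl phosphonoacetate COC(=O)CP(=O)(OC)OC
Why: Horner–Wadsworth–Emmons olefination gives the (E)-cinnamate and brings in the two carbons that become B3 and B2, the aldehyde carbon becoming M2.

Step 7
Reactants: 10 methyl (2E)-3-[2,6-bis(benzyloxy)-4-methoxy-3-methylphenyl]prop-2-enoate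
Product: 11 methyl 3-[2,6-bis(benzyloxy)-4-methoxy-3-methylphenyl]propanoate
Conditions: H2 (1 atm), Pd/C (5%), Ph2S (0.01 equiv), EtOAc, rt
Reagents that add atoms: none
Why: Catalytic hydrogenation over sulfide-moderated palladium on carbon should saturate the conjugated alkene while the poison suppresses hydrogenolysis of the aryl benzyl ethers.

Step 8
Reactants: 11 methyl 3-[2,6-bis(benzyloxy)-4-methoxy-3-methylphenyl]propanoate
Product: 12 methyl 3-[2,6-bis(benzyloxy)-3-butanoyl-4-methoxy-5-methylphenyl]propanoate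
Conditions: n-PrCOCl, SnCl4, CH2Cl2, −40 → 0 °C
Reagents that add atoms: butanoyl chloride CCCC(Cl)=O
Why: Friedel–Crafts acylation at the only unsubstituted ring position, which is ortho or para to all three oxygen donors; low temperature should spare the benzyl ethers.

Step 9
Reactants: 12 methyl 3-[2,6-bis(benzyloxy)-3-butanoyl-4-methoxy-5-methylphenyl]propanoate
Product: 13 3-[2,6-bis(benzyloxy)-3-butanoyl-4-methoxy-5-methylphenyl]propanoic acid
Conditions: LiOH, THF–MeOH–H2O, rt; then 1 M HCl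
Reagents that add atoms: lithium hydroxide [Li+].[OH-]
Why: Saponification of the methyl ester, with the hindered aryl ketone and the ethers inert.

Step 10
Reactants: 13 3-[2,6-bis(benzyloxy)-3-butanoyl-4-methoxy-5-methylphenyl]propanoic acid; 4 (ethynyloxy)tri(propan-2-yl)silane
Product: 16 4-(Ar-methyl)-3-(TIPS-oxy)cyclobut-2-en-1-one (racemic), via acid chloride 14 (not isolated), via monoalkylketene 15 (not isolated)
Conditions: (COCl)2, DMF (cat.), CH2Cl2, 0 °C → rt, evaporate; then slow addition to 4 (1.5 equiv) and Et3N in MeCN, rt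
Reagents that add atoms: none
Why: Dehydrochlorination of 14 gives ketene 15, which the electron-rich ynol ether should trap in a regioselective [2+2] cycloaddition (ketene carbonyl carbon to the alkyne CH), forming the B2–B5 and B3–B4 bonds; the new stereocentre forms as a racemate and is lost in step 16.

Step 11
Reactants: 17 phloroglucinol
Product: 18 1-(2,4,6-trihydroxyphenyl)butan-1-one
Conditions: n-PrCOCl, AlCl3, PhNO2–CH2Cl2, 0 → 45 °C
Reagents that add atoms: butanoyl chloride CCCC(Cl)=O
Why: Friedel–Crafts acylation of phloroglucinol, the first acyl group deactivating the ring against a second.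

Step 12
Reactants: 18 1-(2,4,6-trihydroxyphenyl)butan-1-one
Product: 19 2-butanoyl-3,5-dihydroxy-4,4-dimethylcyclohexa-2,5-dien-1-one (butyrylfilicinic acid)
Conditions: NaOMe (3 equiv), MeI (2.2 equiv), MeOH, 0 °C → rt
Reagents that add atoms: iodomethane CI
Why: Dearomatising double C-methylation of the acylphloroglucinol anion at one ring carbon (phenoxide C-alkylation in a protic solvent) gives the gem-dimethyl acylfilicinic acid.

Step 13
Reactants: 19 2-butanoyl-3,5-dihydroxy-4,4-dimethylcyclohexa-2,5-dien-1-one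
Product: 20 2-butanoyl-3,5-dihydroxy-4,4-dimethyl-6-(prop-2-yn-1-yl)cyclohexa-2,5-dien-1-one
Conditions: HC≡CCH2Br (1.1 equiv), NaOMe (2 equiv), MeOH, 0 °C → rt; acidify
Reagents that add atoms: 3-bromoprop-1-yne C#CCBr
Why: C-Alkylation of the vinylogous acid dianion at its only remaining nucleophilic ring carbon with a soft propargylic halide in a protic solvent; this sets M1 and the carbons that become B1 and B6.

Step 14
Reactants: 20 2-butanoyl-3,5-dihydroxy-4,4-dimethyl-6-(prop-2-yn-1-yl)cyclohexa-2,5-dien-1-one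
Product: 21 2-butanoyl-3,5-dimethoxy-4,4-dimethyl-6-(prop-2-yn-1-yl)cyclohexa-2,5-dien-1-one
Conditions: Me3SiCHN2 (excess), MeOH–toluene, 0 °C → rt
Reagents that add atoms: (trimethylsilyl)diazomethane C[Si](C)(C)C=[N+]=[N-]
Why: O-Methylation of the two acidic enols with a diazoalkane avoids C-methylation and gives non-acidic vinylogous esters that tolerate base, heat and fluoride and hydrolyse in dilute acid.

Step 15
Reactants: 21 2-butanoyl-3,5-dimethoxy-4,4-dimethyl-6-(prop-2-yn-1-yl)cyclohexa-2,5-dien-1-one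
Product: 23 3,5-dimethoxy-4,4-dimethyl-2-[(1Z)-1-(TIPS-oxy)but-1-en-1-yl]-6-[3-(TIPS-oxy)prop-2-yn-1-yl]cyclohexa-2,5-dien-1-one, via dilithium enolate ynolate 22 (not isolated)
Conditions: LiN(SiMe3)2 (3.3 equiv), t-BuOOH (1.1 equiv), THF, −78 → 0 °C; then i-Pr3SiOTf (2.6 equiv), −78 → 0 °C
Reagents that add atoms: tert-butyl hydroperoxide CC(C)(C)OO; triisopropylsilyl trifluoromethanesulfonate CC(C)[Si](C(C)C)(C(C)C)OS(=O)(=O)C(F)(F)F
Why: The first equivalent of base turns the butanoyl ketone into its lithium enolate, which masks it while the acetylide is oxidised to the ynolate (acetylide-to-ynolate oxidation), and both oxygen anions of 22 are then silylated; the Z enol ether is expected from kinetic deprotonation of a ketone with a bulky acyl substituent.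

Step 16
Reactants: 16 4-(Ar-methyl)-3-(TIPS-oxy)cyclobut-2-en-1-one; 23 the ring A siloxyalkyne
Product: 28 2-(A*-methyl)-6-(Ar-methyl)-3,5-bis(TIPS-oxy)phenol, via vinylketene 24 (not isolated), via vinylcyclobutenone adduct 25 (not isolated), via dienylketene 26 (not isolated), via cyclohexa-2,4-dienone 27 (not isolated)
Conditions: toluene (0.2 M), 100 °C, sealed tube, argon
Reagents that add atoms: none
Why: Heating opens cyclobutenone 16 by 4π-electrocyclic cleavage of its C1–C4 bond (B2–B3) to the (2-siloxyvinyl)ketene 24; the nucleophilic, oxygen-remote carbon of siloxyalkyne 23 attacks the ketene carbonyl carbon and a regioselective [2+2] cycloaddition gives 25 with new B1–B2 and B5–B6 bonds. A second 4π opening (of the transient B2–B5 bond) gives dienylketene 26, whose thermal disrotatory 6π-electrocyclisation re-forms B2–B3 in a six-membered ring (27), and enolisation aromatises it to phenol 28. The closest known reaction type is the Danheiser benzannulation of cyclobutenones with siloxyalkynes, used here with a 3-oxygenated cyclobutenone so that a phloroglucinol results. Ring B is thus closed by 6π-electrocyclisation of a ketene-terminated triene, and the four-membered ring of 25 arises by [2+2] cycloaddition and is consumed. No stereocentre survives, since the racemic centres of 16, 25 and 27 are erased on aromatisation. The step needs regiocontrol in the ketene–alkyne union, which the polarity of the siloxyalkyne secures, and chemoselectivity for the ynol ether over the silyl enol ether and the product phenol, which the higher ketenophilicity of the ynol ether and the two ortho arms flanking the new OH should secure.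

Step 17
Reactants: 28 2-(A*-methyl)-6-(Ar-methyl)-3,5-bis(TIPS-oxy)phenol
Product: 29 2-(A-methyl)-4-(Ar-methyl)benzene-1,3,5-triol
Conditions: Bu4NF (3.5 equiv), AcOH (3.5 equiv), THF, 0 °C → rt
Reagents that add atoms: none
Why: Fluoride cleaves the two aryl silyl ethers and the silyl enol ether, which returns the ring A butanoyl ketone, while acetic acid buffers the phenoxides.

Step 18
Reactants: 29 2-(A-methyl)-4-(Ar-methyl)benzene-1,3,5-triol
Product: 30 1-[3-(A-methyl)-5-(Ar-methyl)-2,4,6-trihydroxyphenyl]butan-1-one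
Conditions: (n-PrCO)2O (1.5 equiv), BF3·OEt2, CH2Cl2, 0 °C → rt; aq. NaOAc–MeOH work-up
Reagents that add atoms: butanoic anhydride CCCC(=O)OC(=O)CCC
Why: Friedel–Crafts acylation (with Fries-type transfer of any O-acyl group) at B5, the only free carbon of the trihydroxy ring, while rings A and C carry neither a free hydroxyl nor a ring CH.

Step 19
Reactants: 30 1-[3-(A-methyl)-5-(Ar-methyl)-2,4,6-trihydroxyphenyl]butan-1-one
Product: 31 1-[3-(A-methyl)-5-(Ar'-methyl)-2,4,6-trihydroxyphenyl]butan-1-one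
Conditions: H2 (1 atm), Pd/C (10%), EtOAc–MeOH, rt
Reagents that add atoms: none
Why: Hydrogenolysis of the two aryl benzyl ethers; the tetrasubstituted enol ether double bonds of ring A and the hydrogen-bonded aryl ketones should not be reduced under these mild conditions.

Step 20
Reactants: 31 1-[3-(A-methyl)-5-(Ar'-methyl)-2,4,6-trihydroxyphenyl]butan-1-one
Product: 32 Filixsaure (target)
Conditions: 1 M HCl, THF, 40 °C
Reagents that add atoms: water O
Why: Acid hydrolysis of the two vinylogous methyl esters (addition of water, loss of methanol) releases the enolised ring A triketone and with it the target.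

**Compound list**

1 | ethynyltrimethylsilane | C#C[Si](C)(C)C | starting material
2 | lithium 2-(trimethylsilyl)ethynolate | [Li+].[O-]C#C[Si](C)(C)C | intermediate (not isolated)
3 | trimethyl[(triisopropylsilyloxy)ethynyl]silane | C[Si](C)(C)C#CO[Si](C(C)C)(C(C)C)C(C)C | intermediate
4 | (ethynyloxy)tri(propan-2-yl)silane | C#CO[Si](C(C)C)(C(C)C)C(C)C | intermediate
5 | 2-methylphloroglucinol (2-methylbenzene-1,3,5-triol) | Cc1c(O)cc(O)cc1O | starting material
6 | N-methyl-N-[(2,4,6-trihydroxy-3-methylphenyl)methylidene]methanaminium chloride | C[N+](C)=Cc1c(O)cc(O)c(C)c1O.[Cl-] | intermediate (not isolated)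
7 | 2,4,6-trihydroxy-3-methylbenzaldehyde | O=Cc1c(O)cc(O)c(C)c1O | intermediate
8 | 2,6-dihydroxy-4-methoxy-3-methylbenzaldehyde | O=Cc1c(O)cc(OC)c(C)c1O | intermediate
9 | 2,6-bis(benzyloxy)-4-methoxy-3-methylbenzaldehyde | O=Cc1c(OCc2ccccc2)cc(OC)c(C)c1OCc1ccccc1 | intermediate
10 | methyl (2E)-3-[2,6-bis(benzyloxy)-4-methoxy-3-methylphenyl]prop-2-enoate | COC(=O)/C=C/c1c(OCc2ccccc2)cc(OC)c(C)c1OCc1ccccc1 | intermediate
11 | methyl 3-[2,6-bis(benzyloxy)-4-methoxy-3-methylphenyl]propanoate | COC(=O)CCc1c(OCc2ccccc2)cc(OC)c(C)c1OCc1ccccc1 | intermediate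
12 | methyl 3-[2,6-bis(benzyloxy)-3-butanoyl-4-methoxy-5-methylphenyl]propanoate | COC(=O)CCc1c(OCc2ccccc2)c(C(=O)CCC)c(OC)c(C)c1OCc1ccccc1 | intermediate
13 | 3-[2,6-bis(benzyloxy)-3-butanoyl-4-methoxy-5-methylphenyl]propanoic acid | OC(=O)CCc1c(OCc2ccccc2)c(C(=O)CCC)c(OC)c(C)c1OCc1ccccc1 | intermediate
14 | 3-[2,6-bis(benzyloxy)-3-butanoyl-4-methoxy-5-methylphenyl]propanoyl chloride | ClC(=O)CCc1c(OCc2ccccc2)c(C(=O)CCC)c(OC)c(C)c1OCc1ccccc1 | intermediate (not isolated)
15 | 3-[2,6-bis(benzyloxy)-3-butanoyl-4-methoxy-5-methylphenyl]prop-1-en-1-one (monoalkylketene) | O=C=CCc1c(OCc2ccccc2)c(C(=O)CCC)c(OC)c(C)c1OCc1ccccc1 | intermediate (not isolated)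
16 | 4-{[2,6-bis(benzyloxy)-3-butanoyl-4-methoxy-5-methylphenyl]methyl}-3-(triisopropylsilyloxy)cyclobut-2-en-1-one, racemic | O=C1C=C(O[Si](C(C)C)(C(C)C)C(C)C)C1Cc1c(OCc2ccccc2)c(C(=O)CCC)c(OC)c(C)c1OCc1ccccc1 | intermediate
17 | phloroglucinol | Oc1cc(O)cc(O)c1 | starting material
18 | 1-(2,4,6-trihydroxyphenyl)butan-1-one | CCCC(=O)c1c(O)cc(O)cc1O | intermediate
19 | 2-butanoyl-3,5-dihydroxy-4,4-dimethylcyclohexa-2,5-dien-1-one | CCCC(=O)C1=C(O)C(C)(C)C(O)=CC1=O | intermediate
20 | 2-butanoyl-3,5-dihydroxy-4,4-dimethyl-6-(prop-2-yn-1-yl)cyclohexa-2,5-dien-1-one | CCCC(=O)C1=C(O)C(C)(C)C(O)=C(CC#C)C1=O | intermediate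
21 | 2-butanoyl-3,5-dimethoxy-4,4-dimethyl-6-(prop-2-yn-1-yl)cyclohexa-2,5-dien-1-one | CCCC(=O)C1=C(OC)C(C)(C)C(OC)=C(CC#C)C1=O | intermediate
22 | dilithium (Z)-enolate ynolate of 21 | [Li+].[Li+].CC/C=C(\[O-])C1=C(OC)C(C)(C)C(OC)=C(CC#C[O-])C1=O | intermediate (not isolated)
23 | 3,5-dimethoxy-4,4-dimethyl-2-[(1Z)-1-(triisopropylsilyloxy)but-1-en-1-yl]-6-[3-(triisopropylsilyloxy)prop-2-yn-1-yl]cyclohexa-2,5-dien-1-one | CC/C=C(\O[Si](C(C)C)(C(C)C)C(C)C)C1=C(OC)C(C)(C)C(OC)=C(CC#CO[Si](C(C)C)(C(C)C)C(C)C)C1=O | intermediate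
24 | (3Z)-5-Ar-3-(triisopropylsilyloxy)penta-1,3-dien-1-one (vinylketene) | O=C=C/C(O[Si](C(C)C)(C(C)C)C(C)C)=C/Cc1c(OCc2ccccc2)c(C(=O)CCC)c(OC)c(C)c1OCc1ccccc1 | intermediate (not isolated)
25 | 2-(A*-methyl)-4-[(1Z)-3-Ar-1-(triisopropylsilyloxy)prop-1-en-1-yl]-3-(triisopropylsilyloxy)cyclobut-2-en-1-one, racemic | O=C1C(CC2=C(OC)C(C)(C)C(OC)=C(/C(O[Si](C(C)C)(C(C)C)C(C)C)=C/CC)C2=O)=C(O[Si](C(C)C)(C(C)C)C(C)C)C1/C(O[Si](C(C)C)(C(C)C)C(C)C)=C/Cc1c(OCc2ccccc2)c(C(=O)CCC)c(OC)c(C)c1OCc1ccccc1 | intermediate (not isolated)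
26 | (3E,5Z)-2-(A*-methyl)-7-Ar-3,5-bis(triisopropylsilyloxy)hepta-1,3,5-trien-1-one (dienylketene) | O=C=C(CC1=C(OC)C(C)(C)C(OC)=C(/C(O[Si](C(C)C)(C(C)C)C(C)C)=C/CC)C1=O)/C(O[Si](C(C)C)(C(C)C)C(C)C)=C\C(O[Si](C(C)C)(C(C)C)C(C)C)=C\Cc1c(OCc2ccccc2)c(C(=O)CCC)c(OC)c(C)c1OCc1ccccc1 | intermediate (not isolated)
27 | 2-(A*-methyl)-6-(Ar-methyl)-3,5-bis(triisopropylsilyloxy)cyclohexa-2,4-dien-1-one, racemic | O=C1C(CC2=C(OC)C(C)(C)C(OC)=C(/C(O[Si](C(C)C)(C(C)C)C(C)C)=C/CC)C2=O)=C(O[Si](C(C)C)(C(C)C)C(C)C)C=C(O[Si](C(C)C)(C(C)C)C(C)C)C1Cc1c(OCc2ccccc2)c(C(=O)CCC)c(OC)c(C)c1OCc1ccccc1 | intermediate (not isolated)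
28 | 2-(A*-methyl)-6-(Ar-methyl)-3,5-bis(triisopropylsilyloxy)phenol | Oc1c(CC2=C(OC)C(C)(C)C(OC)=C(/C(O[Si](C(C)C)(C(C)C)C(C)C)=C/CC)C2=O)c(O[Si](C(C)C)(C(C)C)C(C)C)cc(O[Si](C(C)C)(C(C)C)C(C)C)c1Cc1c(OCc2ccccc2)c(C(=O)CCC)c(OC)c(C)c1OCc1ccccc1 | intermediate
29 | 2-(A-methyl)-4-(Ar-methyl)benzene-1,3,5-triol | CCCC(=O)C1=C(OC)C(C)(C)C(OC)=C(Cc2c(O)c(Cc3c(OCc4ccccc4)c(C(=O)CCC)c(OC)c(C)c3OCc3ccccc3)c(O)cc2O)C1=O | intermediate
30 | 1-[3-(A-methyl)-5-(Ar-methyl)-2,4,6-trihydroxyphenyl]butan-1-one | CCCC(=O)C1=C(OC)C(C)(C)C(OC)=C(Cc2c(O)c(Cc3c(OCc4ccccc4)c(C(=O)CCC)c(OC)c(C)c3OCc3ccccc3)c(O)c(C(=O)CCC)c2O)C1=O | intermediate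
31 | 1-[3-(A-methyl)-5-(Ar'-methyl)-2,4,6-trihydroxyphenyl]butan-1-one | CCCC(=O)C1=C(OC)C(C)(C)C(OC)=C(Cc2c(O)c(Cc3c(O)c(C(=O)CCC)c(OC)c(C)c3O)c(O)c(C(=O)CCC)c2O)C1=O | intermediate
32 | Filixsaure | CCCC(=O)C1=C(O)C(Cc2c(O)c(Cc3c(O)c(C)c(OC)c(C(=O)CCC)c3O)c(O)c(C(=O)CCC)c2O)=C(O)C(C)(C)C1=O | target

**Summary**

Total step count: 20.
Longest linear sequence: 13 steps (steps 3–10 and 16–20, from 2-methylphloroglucinol 5).

Steps most likely to fail:

1. Step 16. The bimolecular capture of vinylketene 24 by the bulky siloxyalkyne 23 may be slower than ketene dimerisation, or than thermal decay of 23, at the temperature needed to open the vinylogous-ester-like cyclobutenone. The fallback moves the union of the two large fragments to a room-temperature ketene cycloaddition. It sets out from acid 13, siloxyalkyne 23 and ynol ether 4. Ketene 15, generated from 13 as in step 10, is intercepted by 23 instead of by 4 and should give 2-(A*-methyl)-4-(Ar-methyl)-3-(TIPS-oxy)cyclobut-2-en-1-one F1. Heating F1 with an excess of the small, unhindered ynol ether 4 should then run the same opening, [2+2], opening and 6π sequence to 4-(A*-methyl)-2-(Ar-methyl)-3,5-bis(TIPS-oxy)phenol F2, a silyl-positional isomer of 28. Fluoride under the conditions of step 17 frees all three ring B oxygens, so F2 comes back to the route at 29.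

2. Step 15. Hydroxylation of the enolate carbon, or addition of the acetylide or the peroxide to the ring A dienone, may compete with oxygen transfer to the acetylide in the dianion. The fallback replaces the in situ enolate mask by a discrete protecting group made without strong base. It sets out from 21, which is silylated under soft enolisation (i-Pr3SiOTf, Et3N, CH2Cl2, 0 °C) to 3,5-dimethoxy-4,4-dimethyl-6-(prop-2-yn-1-yl)-2-[(1Z)-1-(TIPS-oxy)but-1-en-1-yl]cyclohexa-2,5-dien-1-one F3. F3 carries no acidic CH other than the alkyne, so one equivalent of LiN(SiMe3)2, LiOO-t-Bu and one equivalent of i-Pr3SiOTf should convert it into the siloxyalkyne, and the route is rejoined at 23.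

3. Step 18. O-Acylation of the ring B hydroxyls without transfer to carbon, and acetolysis of benzyl or enol ethers by the anhydride–BF3 couple, may consume the substrate. The fallback uses a nitrilium electrophile that cannot O-acylate (Houben–Hoesch reaction). It sets out from 29: butanenitrile, ZnCl2 and HCl gas in Et2O at 0 °C should give 1-[3-(A-methyl)-5-(Ar-methyl)-2,4,6-trihydroxyphenyl]butan-1-iminium chloride F4. Warm dilute aqueous acid hydrolyses the iminium group and, in the same operation, the two ring A enol ethers, giving the ring C di-O-benzyl ether of the target F5. Hydrogenolysis under the conditions of step 19 brings F5 back to the route at 32.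

Further compounds
F1 | step 16 | 2-(A*-methyl)-4-(Ar-methyl)-3-(triisopropylsilyloxy)cyclobut-2-en-1-one, racemic | O=C1C(CC2=C(OC)C(C)(C)C(OC)=C(/C(O[Si](C(C)C)(C(C)C)C(C)C)=C/CC)C2=O)=C(O[Si](C(C)C)(C(C)C)C(C)C)C1Cc1c(OCc2ccccc2)c(C(=O)CCC)c(OC)c(C)c1OCc1ccccc1
F2 | step 16 | 4-(A*-methyl)-2-(Ar-methyl)-3,5-bis(triisopropylsilyloxy)phenol | Oc1cc(O[Si](C(C)C)(C(C)C)C(C)C)c(CC2=C(OC)C(C)(C)C(OC)=C(/C(O[Si](C(C)C)(C(C)C)C(C)C)=C/CC)C2=O)c(O[Si](C(C)C)(C(C)C)C(C)C)c1Cc1c(OCc2ccccc2)c(C(=O)CCC)c(OC)c(C)c1OCc1ccccc1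
F3 | step 15 | 3,5-dimethoxy-4,4-dimethyl-6-(prop-2-yn-1-yl)-2-[(1Z)-1-(triisopropylsilyloxy)but-1-en-1-yl]cyclohexa-2,5-dien-1-one | CC/C=C(\O[Si](C(C)C)(C(C)C)C(C)C)C1=C(OC)C(C)(C)C(OC)=C(CC#C)C1=O
F4 | step 18 | 1-[3-(A-methyl)-5-(Ar-methyl)-2,4,6-trihydroxyphenyl]butan-1-iminium chloride | [Cl-].CCCC(=[NH2+])c1c(O)c(CC2=C(OC)C(C)(C)C(OC)=C(C(=O)CCC)C2=O)c(O)c(Cc2c(OCc3ccccc3)c(C(=O)CCC)c(OC)c(C)c2OCc2ccccc2)c1O
F5 | step 18 | ring C di-O-benzyl ether of Filixsaure | CCCC(=O)C1=C(O)C(Cc2c(O)c(Cc3c(OCc4ccccc4)c(C(=O)CCC)c(OC)c(C)c3OCc3ccccc3)c(O)c(C(=O)CCC)c2O)=C(O)C(C)(C)C1=O
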